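The target came slowly. In the elm flask it was still rising between the last two readings, so I read a time exponent from them, and it carries their scatter:

n = ln(26.5% / 7.4%) / ln(40.0 min / 20.0 min) = 1.84

A flask making target at a steady rate gives 1, and elm gave more: the rate was still climbing. That suits the proposed path, in which substrate becomes open intermediate, partner becomes second intermediate, and the two meet to give target. Two second intermediates may also pair to homo product, and partner may decompose.

| flask | substrate | partner | temperature | remark | time |
|---|---|---|---|---|---|
| maple | 0.022 M | 1.2 equiv | 75 °C | run made earlier |  |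
| elm | 0.11 M | 1.2 equiv | 90 °C | run made earlier |  |
| theta | 0.058 M | 1.20 equiv | 90 °C |  | 1.0 h |
| gamma | 0.015 M | 1.20 equiv | 90 °C |  | 1.0 h |
| epsilon | 0.080 M | 1.20 equiv | 90 °C |  | 1.0 h |
| eta | 0.040 M | 1.20 equiv | 90 °C |  | 1.0 h |

| maple: time / min | maple: target / % | elm: time / min | elm: target / % |
|---|---|---|---|
| 20.0 | 0 | 3.00 | 0 |
| 40.0 | 2.6 | 8.00 | 1.1 |
| 60.0 | 0.5 | 20.0 | 7.4 |
| 80.0 | 1.0 | 40.0 | 26.5 |

(scatter of a reading: 1 percentage point)

- what may be going on: substrate -> open intermediate; partner -> second intermediate; open intermediate + second intermediate -> target; 2 second intermediate -> homo product; partner -> decomposition product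

- all flasks from highest to lowest amount of target, in percent of the substrate charged, at 1.0 h (theta / gamma / epsilon / eta)
- the amount of target, in percent of the substrate charged of the flask you put first, at 1.0 h
- the amount of target, in percent of the substrate charged of the flask you put last, at 1.0 h

The new flasks differ from one another in the substrate charge, with the equivalents of partner, the temperature and the time held. I needed the dilution exponent, so I fixed its scale. At fixed time a first-order step gives the same percentage at any charge, which makes 0 the zero. Capture is bimolecular, so if [second intermediate] simply grows with the charge, the exponent is 1. If its making balances its pairing, [second intermediate] follows the square root of the charge, and the exponent is 0.5. I took the middle, 0.750, as the dilution exponent: the power of the charge by which target, in percent of the substrate charged, grows at fixed time.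

Carrying elm forward to 1.0 h and then down to each charge, I reckoned:

elm: 26.5% × (60 min / 40.0 min)^n = 55.9%

epsilon: 44.0%; gamma: 12.5%

The forecast, separately, gave epsilon > theta > eta > gamma, with 40% first and 14% last, saying “I take an exponent of about 0.7”. Its top lies below mine and its low above mine.

The simulation gave epsilon > theta > eta > gamma, from 37.3% in epsilon down to 13.1% in gamma.

    substrate → open intermediate (k = 8.54 × 10⁻⁴ s⁻¹, Ea = 101 kJ mol⁻¹)
    partner → second intermediate (k = 4.84 × 10⁻⁴ s⁻¹, Ea = 104 kJ mol⁻¹)
    open intermediate + second intermediate → target (k = 0.00605 M⁻¹ s⁻¹, Ea = 81.0 kJ mol⁻¹)
    2 second intermediate → homo product (k = 0.00291 M⁻¹ s⁻¹, Ea = 74.0 kJ mol⁻¹)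
    partner → decomposition product (k = 2.69 × 10⁻⁶ s⁻¹, Ea = 122 kJ mol⁻¹)
    (constants at 90 °C)

Substrate left at 1.00 h stood at 4.6% in epsilon and 4.6% in gamma, the same share at both charges, as a first-order step gives at the zero of the scale. Between those two flasks the target gave an exponent of 0.627, lower than m. Taking m upward from gamma to a neighbour flask charged with 0.032 M of substrate gives 23.0%, and that neighbour held 22.6%.

The earlier runs and the new flask were computed with constants of no real substance.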